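Assumption (sense of induction): the (Ra,R,R) enantiomer of the binaphthol-derived N,N-bis(1-phenylethyl)phosphoramidite is taken to direct the nucleophile to the Re face of the substituted allyl terminus, in line with the sense known for cinnamyl-type carbonates. If the (R)-carbinol reverses this sense, the mirror-image ligand is used and nothing else changes.

## Structural features

The target is one tetrahydrofuran ring (O1, C2, C3, C4, C5) that joins two electron-rich arenes. C2 carries the 3,4-dimethoxyphenyl ring, C3 a hydroxymethyl group, C4 the 3,4,5-trimethoxybenzoyl group through the ketone carbon C7', and C5 is an unsubstituted OCH2. The three stereocentres C2 (R), C3 (R) and C4 (S) are contiguous, with aryl and hydroxymethyl cis (2,3-cis) and hydroxymethyl and aroyl trans (3,4-trans). C2 is a benzylic ether carbon on a donor-substituted ring and can ionise under acid, which would relax the crowded 2,3-cis pair to 2,3-trans. C4 is α to the ketone and epimerisable, though its required configuration is the favoured one, and O1–C5–C4–C7'=O is a β-alkoxy ketone that can open by base-induced elimination. The real difficulty is the 2,3-cis pair in one absolute configuration, since neither C2 nor C3 can be corrected by equilibration, together with three oxygenated carbons (C5, C7', the C3 CH2OH) at different oxidation levels. The key step exploits the fact that, once the hydroxymethyl carbon is read as the inner carbon of a vinyl group, C3 is a branched allylic carbon between the C2 carbinol and C4, and C4 is the central carbon of a 1,3-dicarbonyl unit made of C5 (as formyl) and C7' (aryl ketone). The formyl carbon enters one oxidation level above the C5 methylene, so a conjugate reduction follows the ring closure and is also where C4 is set.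

## Logic of the disconnections

16 to 14: the C3 hydroxymethyl carbon of 16 is traced back to the inner carbon of a vinyl group, so the terminal C=C bond of 14 is the bond cut, and the aldehyde 15 lies in between. The cut is made there because a vinyl group at C3 is what a branched allylic substitution leaves behind. The skeleton is not simplified, but 14 has no free hydroxyl and needs no protecting group. The forward step must cleave one alkene beside two donor-substituted arenes, reduce the aldehyde of 15 but not the aryl ketone, and do so before C3 (then α to a formyl group) can epimerise. This saves the reduce-everything and re-oxidise detour, which is kept in reserve.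

14 to 12: the C4–H and C5–H bonds are removed, which introduces the C4=C5 double bond. The reason is that the β-alkoxy enone of 12 is the direct product of a cyclodehydration, so C5 can enter as a formyl carbon. C4 is no longer a stereocentre in 12. The forward step needs a 1,4-delivery of hydride that leaves the vinyl group and the ketone alone. Protonation at C4 is expected to give mainly 13 first, so an equilibration to the 3,4-trans ketone 14 is required.

12 to 6 and 9: the bonds cut are O1–C5 and C3–C4. Cutting O1–C5 (through 11) is a retro-condensation of the C2 hydroxyl with a formyl group; cutting C3–C4 in 10 is a retro-allylic alkylation at the substituted allyl terminus. The molecule falls into two halves of similar size, each with one arene, and only the C2 stereocentre has to exist beforehand; the ring, both bonds and the C3 stereocentre arise in one flask. The forward step must attack the substituted terminus, through carbon and not oxygen of 9, on the face that puts vinyl cis to aryl. The hydroxyl must close on the formyl carbon and not on the ketone, and the acid must be weak enough to leave C2 intact.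

6 to 4 and 5: the C=C bond of 6 is cut as a cross-metathesis retron. This reaches a simple vinyl carbinol and a commercial allyl carbonate. The forward step must give the E alkene without redox isomerisation or ionisation of the free benzylic allylic alcohol.

4 to 3, then to 1 and 2: 4 is one enantiomer of 3, and 3 is cut at the carbinol C–C bond. A resolution is accepted, at the price of half the material, because it uses the hydroxyl and the alkene that are already present and adds no protecting group. It must leave the (R) enantiomer behind, which fixes the enantiomer of the chiral controller.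

9 to 7 and 8: the C4–C5 bond is cut as a crossed ester condensation. Only one partner is enolisable, and the product leaves the equilibrium as its salt, which is also the form in which it is used.

## Other disconnections considered

Alternative 1: The cut is at C4–C7' and C7'–aryl, with carbon monoxide as the one-carbon link. In the forward step Pd(OAc)2 with a chelating bisphosphine would convert 5-iodo-1,2,3-trimethoxybenzene A3 into an aroyl complex of divalent palladium under CO. This would acylate C4 of the silyl-protected cis-2-aryl-3-(hydroxymethyl)-2,3-dihydrofuran A2 to give the alkoxyenone A1.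
- In its favour: it is a late three-component union, and the C3 carbon is already at the alcohol oxidation level. No alkene cleavage and no chemoselective reduction are needed afterwards, and on that point it is better than the chosen plan.
- Equal: A1 is the same kind of β-alkoxy enone as 12, so the conjugate reduction and the thermodynamic setting of C4 are the same, and the number of steps after the key step (reduction, desilylation) is the same.
- Against: the key step closes no ring and makes no stereocentre, so A2 must be built beforehand with the ring and the whole 2,3-cis pair.
- Against, mechanism: aryl-palladium species add to cyclic enol ethers at the carbon next to oxygen, whereas the acyl group is needed at C4. After syn insertion the metal sits on C5 and the only β-hydrogen (on C4) is anti to it, so the usual syn β-hydride elimination cannot restore the C4=C5 bond; a base-mediated anti elimination would have to be assumed. Direct arylation without CO uptake also competes.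
- Overall: the chosen plan makes two bonds, the ring and one stereocentre in its key step; this alternative makes two bonds only and pays with a longer route to A2.

Alternative 2: The cut is at C4–C5, with the C7' oxygen introduced in the same step. In the forward step Bu3SnH under air would convert the phenylselanylmethyl ether A5 into an O–CH2 radical, which closes 5-exo onto the styrene. The benzylic radical at C7' is then trapped by oxygen to give the carbinol A4.
- In its favour: the ring closes by C–C bond formation under neutral conditions, which is kinder to the acid-sensitive C2 than the acid phase of the chosen key step. C5 and the C3 carbon are at their final oxidation levels, so neither a conjugate reduction nor an alkene cleavage is needed. On both points it is better.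
- Equal: C4 can be corrected after oxidation to the ketone, as in the chosen plan, and two steps follow the key step (oxidation of the carbinol mixture, desilylation).
- Against: both C2 and C3 must be set before the key step in an acyclic precursor, and a hindered benzylic alkoxide must be alkylated with a selenomethyl halide.
- Against, selectivity: in the chair-like transition state the C3 substituent favours 3,4-trans, but the C2 aryl group favours 2,4-cis, and in the 2,3-cis series these oppose each other. Oxygen trapping also competes with hydrogen transfer from the tin hydride, which would give the deoxygenated product.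
- Against, practice: stoichiometric tin and selenium residues.
- Overall: comparable in steps after the key event, but longer before it, and it relies on substrate control where the chosen plan uses a catalyst.

Alternative 3: The cut is at C2–C3. In the forward step Me3SiOTf at low temperature would ionise the 4,5-dihydro-1,3-dioxepine A7 at its acetal carbon to an oxocarbenium–enolate pair. Recombination at carbon contracts the seven-membered ring to the tetrahydrofuran-3-carbaldehyde A6.
- In its favour: C2 and C3 are both created in one step, relayed from the single stereocentre that becomes C4, without a chiral catalyst at that stage. The kinetic 2,3-cis-3,4-trans outcome is the one required. There is no alkoxyenone and hence no conjugate reduction. On these points it is better.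
- Equal: A6 is an epimerisable aldehyde of the same kind as 15 and needs the same careful reduction. An oxidative cleavage beside two electron-rich arenes is also required (the 1-arylvinyl group to the ketone), so the end-game is of equal length and difficulty.
- Against: the absolute configuration rests on A7, which must be obtained enantioenriched at a carbon flanked by an enol ether and a 1-arylvinyl group, and no short way to it is evident.
- Against, mechanism: the donor-substituted aryl acetal ionises reversibly, so the kinetic 2,3-cis product may drift to 2,3-trans under the Lewis acid if the temperature rises.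
- Overall: more elegant stereochemically, weaker in the supply of its precursor. The chosen plan draws its chirality from a resolution and a catalyst, both applied to simple compounds.

Key step: step 5

## Route

Step 1
Reactants: 1 veratraldehyde (3,4-dimethoxybenzaldehyde); 2 vinylmagnesium bromide
Product: 3 rac-1-(3,4-dimethoxyphenyl)prop-2-en-1-ol
Conditions: 2 (1.2 equiv), THF, 0 °C; aq. NH4Cl
Reagents that add atoms: none
Why: 1,2-Addition of the vinyl Grignard reagent to the aldehyde; the carbinol centre is formed without control and is resolved in step 2.

Step 2
Reactants: 3 rac-1-(3,4-dimethoxyphenyl)prop-2-en-1-ol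
Product: 4 (R)-1-(3,4-dimethoxyphenyl)prop-2-en-1-ol
Conditions: Ti(OiPr)4 (0.2 equiv), D-(−)-diisopropyl tartrate (0.24 equiv), t-BuOOH (0.6 equiv), 4 Å MS, CH2Cl2, −20 °C
Reagents that add atoms: none
Why: Sharpless kinetic resolution: with the (S,S)-tartrate the complex of tetravalent titanium epoxidises the (S)-enantiomer of the secondary allylic alcohol faster, so the (R)-alcohol should be left in high enantiomeric purity once a little more than half of 3 is consumed. This fixes C2 of the target.

Step 3
Reactants: 4 (R)-1-(3,4-dimethoxyphenyl)prop-2-en-1-ol; 5 allyl methyl carbonate
Product: 6 (R,E)-4-(3,4-dimethoxyphenyl)-4-hydroxybut-2-en-1-yl methyl carbonate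
Conditions: 5 (3 equiv), second-generation Grubbs catalyst (H2IMes)(PCy3)Cl2Ru=CHPh (5 mol%), CH2Cl2, 40 °C
Reagents that add atoms: none
Why: Olefin cross-metathesis between a slowly homodimerising secondary allylic alcohol and an excess of a rapidly exchanging allyl carbonate should give the E alkene under thermodynamic control. The carbinol centre is not involved and the free hydroxyl is tolerated by the ruthenium carbene.

Step 4
Reactants: 7 3',4',5'-trimethoxyacetophenone; 8 ethyl formate
Product: 9 sodium 3-oxo-3-(3,4,5-trimethoxyphenyl)prop-1-en-1-olate (sodium enolate of 3-oxo-3-(3,4,5-trimethoxyphenyl)propanal)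
Conditions: NaOMe (1.1 equiv), 8 (3 equiv), Et2O, 0 °C to rt; salt collected by filtration
Reagents that add atoms: sodium methoxide, [Na+].[O-]C
Why: Crossed Claisen condensation (formylation) of the methyl ketone enolate with the non-enolisable formate ester. The sparingly soluble sodium enolate precipitates, which drives the equilibrium and means the self-condensing free formyl ketone is never handled.

Step 5
Reactants: 6 (R,E)-4-(3,4-dimethoxyphenyl)-4-hydroxybut-2-en-1-yl methyl carbonate; 9 sodium 3-oxo-3-(3,4,5-trimethoxyphenyl)prop-1-en-1-olate
Product: 12 [(4S,5R)-5-(3,4-dimethoxyphenyl)-4-ethenyl-4,5-dihydrofuran-3-yl](3,4,5-trimethoxyphenyl)methanone, the (2R,3S)-2-aryl-3-vinyl-4-aroyl-2,3-dihydrofuran (2,3-cis), via branched C-allylated hydroxy formyl ketone 10 (not isolated), via cyclic hemiacetal 11 (not isolated)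
Conditions: [Ir(cod)Cl]2 (2 mol%), (Ra,R,R)-phosphoramidite (4 mol%), n-PrNH2, THF, 50 °C, then volatiles removed; 6, 9 (1.5 equiv), THF, rt; then AcOH (3 equiv), PPTS (0.2 equiv), 4 Å MS, 40 °C
Reagents that add atoms: none
Why: Proposed new method: the closest known reaction type is the iridium–phosphoramidite allylic alkylation of linear allyl carbonates with stabilised enolates (malonates, β-keto esters, 1,3-diketones), which gives branched products by outer-sphere attack on an allyl complex; a β-ketoaldehyde enolate is the same kind of soft, delocalised carbon nucleophile, and the cyclodehydration that follows is the ordinary acid-catalysed conversion of a hydroxymethylene ketone and an alcohol into an alkoxymethylene ketone, here intramolecular. The cyclometalated complex of monovalent iridium ionises the methyl carbonate of 6 (loss of CO2 and methoxide) to a syn-allyl complex of trivalent iridium, and the enolate 9 attacks the substituted terminus through carbon, anti to the metal, which forms C3–C4 and gives 10 (held as its enolate after proton transfer to methoxide). On acidification the C2 hydroxyl adds to the formyl carbon in a 5-exo-trig closure to the hemiacetal 11 (O1–C5), and loss of water, driven by conjugation of the new enol ether with the aryl ketone, gives 12. The C3 stereocentre is set by the catalyst: the (Ra,R,R) ligand is chosen to deliver the nucleophile to the Re face of the allyl terminus, which places the vinyl group cis to the aryl group on the untouched (R)-carbinol carbon and makes C3 (S). Branched over linear attack is the inherent preference of this catalyst class for a monosubstituted allyl unit; C- over O-alkylation should be favoured by the soft allyl electrophile and by the reversibility of O-allylation of so stabilised an enolate; a second allylation is held back by the excess of 9 and by the hindered product enolate. The free hydroxyl cannot close on the far allyl terminus because the E carbonate gives a syn-allyl complex, and it is not deprotonated by the weakly basic enolate. In the closure the aldehyde, far more electrophilic than the donor-substituted aryl ketone, takes the hydroxyl, and the weak acids (AcOH, PPTS) are chosen so that the benzylic C2–O bond does not ionise.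

Step 6
Reactants: 12 [(4S,5R)-5-(3,4-dimethoxyphenyl)-4-ethenyl-4,5-dihydrofuran-3-yl](3,4,5-trimethoxyphenyl)methanone
Product: 14 [(3S,4S,5R)-5-(3,4-dimethoxyphenyl)-4-ethenyltetrahydrofuran-3-yl](3,4,5-trimethoxyphenyl)methanone (2,3-cis-3,4-trans), via all-cis C4-epimeric ketone 13 (not isolated)
Conditions: [(Ph3P)CuH]6 (0.5 equiv), H2O (3 equiv), degassed toluene, rt; then DBU (0.2 equiv), rt
Reagents that add atoms: none
Why: Copper hydride conjugate reduction: hydrocupration of the polarised C4=C5 bond of the β-alkoxy enone leaves the isolated vinyl group, the aryl ketone and the arenes alone, and water protonates the copper enolate, mainly from the open face, to give 13. DBU then equilibrates the ketone α-centre through the enolate to 14, in which the aroyl group is trans to both cis substituents, so C4 is set under thermodynamic control.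

Step 7
Reactants: 14 [(3S,4S,5R)-5-(3,4-dimethoxyphenyl)-4-ethenyltetrahydrofuran-3-yl](3,4,5-trimethoxyphenyl)methanone
Product: 16 [(3S,4R,5R)-5-(3,4-dimethoxyphenyl)-4-(hydroxymethyl)tetrahydrofuran-3-yl](3,4,5-trimethoxyphenyl)methanone, the target, (2R,3R,4S) in the ring locants used here, via keto aldehyde 15 (not isolated)
Conditions: O3, CH2Cl2–MeOH (4:1), Sudan Red 7B end-point, −78 °C; PPh3 (1.2 equiv), −78 to 0 °C; NaBH4 (1.5 equiv), −78 °C; acetone, aq. NH4Cl
Reagents that add atoms: ozone, [O-][O+]=O
Why: Ozonolysis with reductive work-up, then chemoselective borohydride reduction: ozone, stopped at the dye end-point, cleaves the only alkene before the donor-substituted arenes react, PPh3 reduces the peroxidic intermediates to 15, and NaBH4 at −78 °C should reduce the aldehyde much faster than the hindered, donor-deactivated aryl ketone. No stereocentre is formed; C3 keeps its configuration because 15 is generated and consumed cold under near-neutral conditions.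

## Compound list

1 | veratraldehyde (3,4-dimethoxybenzaldehyde) | COc1ccc(C=O)cc1OC | starting material
2 | vinylmagnesium bromide | C=C[Mg]Br | starting material
3 | rac-1-(3,4-dimethoxyphenyl)prop-2-en-1-ol | COc1ccc(C(O)C=C)cc1OC | intermediate
4 | (R)-1-(3,4-dimethoxyphenyl)prop-2-en-1-ol | COc1ccc([C@H](O)C=C)cc1OC | intermediate
5 | allyl methyl carbonate | C=CCOC(=O)OC | starting material
6 | (R,E)-4-(3,4-dimethoxyphenyl)-4-hydroxybut-2-en-1-yl methyl carbonate | COc1ccc([C@H](O)/C=C/COC(=O)OC)cc1OC | intermediate
7 | 3',4',5'-trimethoxyacetophenone | CC(=O)c1cc(OC)c(OC)c(OC)c1 | starting material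
8 | ethyl formate | CCOC=O | starting material
9 | sodium 3-oxo-3-(3,4,5-trimethoxyphenyl)prop-1-en-1-olate | [Na+].[O-]C=CC(=O)c1cc(OC)c(OC)c(OC)c1 | intermediate
10 | 2-[(1R,2S)-1-(3,4-dimethoxyphenyl)-1-hydroxybut-3-en-2-yl]-3-oxo-3-(3,4,5-trimethoxyphenyl)propanal (the carbon between the two carbonyl groups unconfigured, largely enolised) | COc1ccc([C@H](O)[C@@H](C=C)C(C=O)C(=O)c2cc(OC)c(OC)c(OC)c2)cc1OC | intermediate
11 | [(4S,5R)-5-(3,4-dimethoxyphenyl)-4-ethenyl-2-hydroxytetrahydrofuran-3-yl](3,4,5-trimethoxyphenyl)methanone (mixture at the two unconfigured ring carbons) | COc1ccc([C@@H]2OC(O)C(C(=O)c3cc(OC)c(OC)c(OC)c3)[C@@H]2C=C)cc1OC | intermediate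
12 | [(4S,5R)-5-(3,4-dimethoxyphenyl)-4-ethenyl-4,5-dihydrofuran-3-yl](3,4,5-trimethoxyphenyl)methanone | COc1ccc([C@@H]2OC=C(C(=O)c3cc(OC)c(OC)c(OC)c3)[C@@H]2C=C)cc1OC | intermediate
13 | [(3R,4S,5R)-5-(3,4-dimethoxyphenyl)-4-ethenyltetrahydrofuran-3-yl](3,4,5-trimethoxyphenyl)methanone (all-cis) | COc1ccc([C@@H]2OC[C@H](C(=O)c3cc(OC)c(OC)c(OC)c3)[C@@H]2C=C)cc1OC | intermediate
14 | [(3S,4S,5R)-5-(3,4-dimethoxyphenyl)-4-ethenyltetrahydrofuran-3-yl](3,4,5-trimethoxyphenyl)methanone | COc1ccc([C@@H]2OC[C@@H](C(=O)c3cc(OC)c(OC)c(OC)c3)[C@@H]2C=C)cc1OC | intermediate
15 | (2R,3S,4S)-2-(3,4-dimethoxyphenyl)-4-(3,4,5-trimethoxybenzoyl)tetrahydrofuran-3-carbaldehyde | COc1ccc([C@@H]2OC[C@@H](C(=O)c3cc(OC)c(OC)c(OC)c3)[C@@H]2C=O)cc1OC | intermediate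
16 | [(3S,4R,5R)-5-(3,4-dimethoxyphenyl)-4-(hydroxymethyl)tetrahydrofuran-3-yl](3,4,5-trimethoxyphenyl)methanone | COc1ccc([C@@H]2OC[C@@H](C(=O)c3cc(OC)c(OC)c(OC)c3)[C@@H]2CO)cc1OC | target

## Step count and least certain steps

Total: 7 steps. Longest linear sequence: 6 steps (steps 1, 2, 3, 5, 6, 7); step 4 is the one-step branch.

Step 5 (key step, proposed new method).
- What may go wrong: O-allylation or attack at the unsubstituted terminus; loss of the formyl group by methoxide-induced retro-Claisen cleavage; low facial selectivity if the (R)-carbinol and the ligand form a mismatched pair; slow reaction because the salt dissolves poorly; erosion of C2 or drift of the double bonds toward the aromatic furan during the acid phase.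
- Fallback (known chemistry only, from 6 and 7, back at 12): the hydroxyl of 6 is silylated (t-BuMe2SiCl, imidazole) to (R,E)-4-(tert-butyldimethylsilyloxy)-4-(3,4-dimethoxyphenyl)but-2-en-1-yl methyl carbonate F1. Ketone 7 is converted (Me3SiOTf, Et3N) into trimethyl{[1-(3,4,5-trimethoxyphenyl)ethenyl]oxy}silane F2. The two are joined by the established iridium-catalysed allylation of ketone silyl enol ethers ([Ir(cod)Cl]2, the same ligand, CsF, ZnF2) to the branched ketone (3R,4R)-4-(tert-butyldimethylsilyloxy)-4-(3,4-dimethoxyphenyl)-3-ethenyl-1-(3,4,5-trimethoxyphenyl)butan-1-one F3. Claisen formylation at its only α-methylene (NaH, 8) gives the silyl-protected formyl ketone 2-[(1R,2S)-1-(tert-butyldimethylsilyloxy)-1-(3,4-dimethoxyphenyl)but-3-en-2-yl]-3-oxo-3-(3,4,5-trimethoxyphenyl)propanal F4. Bu4NF buffered with AcOH frees the hydroxyl (10), and PPTS closes and dehydrates through 11 to 12. The same two bonds are made, one at a time, with a nucleophile class already established for this catalyst.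

Step 6.
- What may go wrong: sluggish hydride transfer to the donor-deactivated C5; competing 1,2-reduction of the ketone; ring opening by β-elimination of the C2 alkoxide from the enolate; incomplete equilibration at C4.
- Fallback (from 12, back at 14): the hydrometalation is replaced by direct nucleophilic 1,4-addition of a hindered borohydride, LiBH(s-Bu)3 in THF at −78 °C, as is routine for cyclic β-alkoxy enones. A buffered protonation and the same DBU equilibration follow. No new compound is made (F0).

Step 7.
- What may go wrong: over-oxidation of the arenes by ozone; epimerisation at C3 while 15 is present; partial reduction of the aryl ketone.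
- Fallback (from 14, back at 16): chemoselectivity is given up. Ozonolysis followed by excess NaBH4 at 0 °C to rt reduces both carbonyl groups, the aldehyde as soon as it forms, to the diol [(3S,4R,5R)-5-(3,4-dimethoxyphenyl)-4-(hydroxymethyl)tetrahydrofuran-3-yl](3,4,5-trimethoxyphenyl)methanol F5 (mixture at the carbinol carbon). MnO2 in CH2Cl2 then re-oxidises only the benzylic alcohol to give 16, at the cost of one more step.

Step 2.
- What may go wrong: slow epoxidation of the monosubstituted vinyl group, hence a modest rate difference between the enantiomers; ionisation of the donor-substituted benzylic allylic alcohol by the Lewis acid; loss of half the material at best.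
- Fallback (from 1, back at 4): resolution is replaced by asymmetric synthesis. Ethynyltrimethylsilane is added to 1 with Me2Zn and the enantiomer of 2,6-bis{[2-(hydroxydiphenylmethyl)pyrrolidin-1-yl]methyl}-4-methylphenol that directs the alkynylzinc to the Re face of the aldehyde. This gives (S)-1-(3,4-dimethoxyphenyl)-3-(trimethylsilyl)prop-2-yn-1-ol F6. K2CO3 in MeOH removes the silyl group to give (R)-1-(3,4-dimethoxyphenyl)prop-2-yn-1-ol F7. Semi-hydrogenation (H2, Pd on CaCO3 poisoned with Pb(OAc)2, quinoline) then gives 4.

## Further compounds

F1 | step 5 | (R,E)-4-[(tert-butyldimethylsilyl)oxy]-4-(3,4-dimethoxyphenyl)but-2-en-1-yl methyl carbonate | COc1ccc([C@H](O[Si](C)(C)C(C)(C)C)/C=C/COC(=O)OC)cc1OC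
F2 | step 5 | trimethyl{[1-(3,4,5-trimethoxyphenyl)ethenyl]oxy}silane | C=C(O[Si](C)(C)C)c1cc(OC)c(OC)c(OC)c1
F3 | step 5 | (3R,4R)-4-[(tert-butyldimethylsilyl)oxy]-4-(3,4-dimethoxyphenyl)-3-ethenyl-1-(3,4,5-trimethoxyphenyl)butan-1-one | COc1ccc([C@H](O[Si](C)(C)C(C)(C)C)[C@@H](C=C)CC(=O)c2cc(OC)c(OC)c(OC)c2)cc1OC
F4 | step 5 | 2-[(1R,2S)-1-[(tert-butyldimethylsilyl)oxy]-1-(3,4-dimethoxyphenyl)but-3-en-2-yl]-3-oxo-3-(3,4,5-trimethoxyphenyl)propanal | COc1ccc([C@H](O[Si](C)(C)C(C)(C)C)[C@@H](C=C)C(C=O)C(=O)c2cc(OC)c(OC)c(OC)c2)cc1OC
F0 | step 6 | none | none
F5 | step 7 | [(3S,4R,5R)-5-(3,4-dimethoxyphenyl)-4-(hydroxymethyl)tetrahydrofuran-3-yl](3,4,5-trimethoxyphenyl)methanol, mixture at the carbinol carbon | COc1ccc([C@@H]2OC[C@@H](C(O)c3cc(OC)c(OC)c(OC)c3)[C@@H]2CO)cc1OC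
F6 | step 2 | (S)-1-(3,4-dimethoxyphenyl)-3-(trimethylsilyl)prop-2-yn-1-ol | COc1ccc([C@H](O)C#C[Si](C)(C)C)cc1OC
F7 | step 2 | (R)-1-(3,4-dimethoxyphenyl)prop-2-yn-1-ol | COc1ccc([C@H](O)C#C)cc1OC
A1 | alternative 1 | [(4R,5R)-4-{[(tert-butyldiphenylsilyl)oxy]methyl}-5-(3,4-dimethoxyphenyl)-4,5-dihydrofuran-3-yl](3,4,5-trimethoxyphenyl)methanone | COc1ccc([C@@H]2OC=C(C(=O)c3cc(OC)c(OC)c(OC)c3)[C@@H]2CO[Si](c4ccccc4)(c5ccccc5)C(C)(C)C)cc1OC
A2 | alternative 1 | tert-butyl{[(2R,3R)-2-(3,4-dimethoxyphenyl)-2,3-dihydrofuran-3-yl]methoxy}diphenylsilane | COc1ccc([C@@H]2OC=C[C@@H]2CO[Si](c3ccccc3)(c4ccccc4)C(C)(C)C)cc1OC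
A3 | alternative 1 | 5-iodo-1,2,3-trimethoxybenzene | COc1cc(I)cc(OC)c1OC
A4 | alternative 2 | [(3S,4R,5R)-4-{[(tert-butyldiphenylsilyl)oxy]methyl}-5-(3,4-dimethoxyphenyl)tetrahydrofuran-3-yl](3,4,5-trimethoxyphenyl)methanol, mixture at the carbinol carbon | COc1ccc([C@@H]2OC[C@@H](C(O)c3cc(OC)c(OC)c(OC)c3)[C@@H]2CO[Si](c4ccccc4)(c5ccccc5)C(C)(C)C)cc1OC
A5 | alternative 2 | tert-butyl{[(2R,3E)-2-[(R)-(3,4-dimethoxyphenyl)(phenylselanylmethoxy)methyl]-4-(3,4,5-trimethoxyphenyl)but-3-en-1-yl]oxy}diphenylsilane | COc1ccc([C@H](OC[Se]c2ccccc2)[C@@H](CO[Si](c2ccccc2)(c2ccccc2)C(C)(C)C)/C=C/c2cc(OC)c(OC)c(OC)c2)cc1OC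
A6 | alternative 3 | (2R,3S,4R)-2-(3,4-dimethoxyphenyl)-4-[1-(3,4,5-trimethoxyphenyl)ethenyl]tetrahydrofuran-3-carbaldehyde | COc1ccc([C@@H]2OC[C@@H](C(=C)c3cc(OC)c(OC)c(OC)c3)[C@@H]2C=O)cc1OC
A7 | alternative 3 | (5R)-2-(3,4-dimethoxyphenyl)-5-[1-(3,4,5-trimethoxyphenyl)ethenyl]-4,5-dihydro-1,3-dioxepine, either configuration at the acetal carbon | COc1ccc(C2OC[C@@H](C(=C)c3cc(OC)c(OC)c(OC)c3)C=CO2)cc1OC
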